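**Strategy**

The route rests on cutting both bonds to the C5 carbonyl carbon of the acyclic 3,5-dione: C4–C5 and C5–C6. C5 is introduced as a doubly nucleophilic acyl equivalent, the C2 carbon of a 2-silyl-1,3-dithiane. In one flask it opens a terminal epoxide carrying the benzyl-protected guaiacyl ring and C1–C4, relays its charge back to C5 by C-to-O silyl migration, and is then alkylated by the undecyl iodide (C6–C16). The step exploits the 1,3-relationship of the C3 oxygen and the C5 carbonyl carbon; no ring is formed. The precursor is a racemic 2-(2-arylethyl)oxirane, whose C3 oxygen emerges silylated, keeping the enolisable diketone hidden until the end.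

Key step: step 4

Assumption: chain carbons are numbered C1 (benzylic) to C16 (terminal methyl). C3 is carried as a racemate because it ends as a ketone, and the target has no stereocentre. The target is drawn as the diketo tautomer although it should exist largely as its enol.

**Route**

Step 1
Reactants: 1 4-benzyloxy-3-methoxybenzyl alcohol
Product: 2 4-benzyloxy-3-methoxybenzyl chloride
Conditions: SOCl2, CH2Cl2, 0 °C to rt; used crude
Reagents that add atoms: thionyl chloride, O=S(Cl)Cl
Why: Deoxychlorination of an electron-rich benzylic alcohol via its chlorosulfite should be fast at 0 °C, and the aryl benzyl and methyl ethers are inert to SOCl2, the chloride being used at once because such benzylic chlorides self-condense on storage.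

Step 2
Reactants: 2 4-benzyloxy-3-methoxybenzyl chloride; 3 allylmagnesium bromide
Product: 4 4-(4-benzyloxy-3-methoxyphenyl)but-1-ene
Conditions: allylmagnesium bromide (Et2O solution, excess), THF, 0 °C to rt
Reagents that add atoms: none
Why: Uncatalysed Grignard alkylation, in which the allyl Grignard reagent should displace the activated benzylic chloride by SN2 and join C1 to C2 without touching the aryl ethers.

Step 3
Reactants: 4 4-(4-benzyloxy-3-methoxyphenyl)but-1-ene
Product: 5 racemic 2-[2-(4-benzyloxy-3-methoxyphenyl)ethyl]oxirane
Conditions: mCPBA, CH2Cl2, 0 °C to rt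
Reagents that add atoms: mCPBA (3-chloroperoxybenzoic acid), O=C(OO)c1cccc(Cl)c1
Why: Prilezhaev epoxidation of the only alkene by concerted oxygen transfer should give the terminal epoxide; the new C3 stereocentre is formed as a racemate on purpose, since C3 ends as a ketone.

Step 4
Reactants: 6 2-(tert-butyldimethylsilyl)-1,3-dithiane; 5 racemic 2-[2-(4-benzyloxy-3-methoxyphenyl)ethyl]oxirane; 7 1-iodoundecane
Product: 11 racemic 2-[4-(4-benzyloxy-3-methoxyphenyl)-2-(tert-butyldimethylsilyloxy)butyl]-2-undecyl-1,3-dithiane, via lithiated silyl dithiane 8 (not isolated), via lithium alkoxide adduct 9 (not isolated), via silyl-shifted dithianyllithium 10 (not isolated)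
Conditions: t-BuLi (slight deficit relative to 6), Et2O, −78 to −45 °C; then 5, −78 to −25 °C; then 7, HMPA, THF, −78 °C to rt
Reagents that add atoms: none
Why: t-BuLi removes the C2 proton of 6 to give carbanion 8, stabilised by silicon and two sulfurs, which opens epoxide 5 by SN2 at its unsubstituted CH2 carbon (C4–C5 bond) to give alkoxide 9. On adding HMPA the lithium alkoxide attacks silicon and a 1,4-Brook rearrangement moves the silyl group from C5 to the C3 oxygen, regenerating a dithiane carbanion 10 that displaces iodide from 7 (C5–C6 bond). The closest known reaction type is the solvent-gated multicomponent silyl-dithiane linchpin coupling (anion relay), ending in a Corey–Seebach alkylation. No ring is closed and no new stereocentre is created; C3 arrives racemic from the epoxide and is oxidised later. The step needs regioselective opening at the terminal carbon, secured by the monosubstituted epoxide, and a fixed order of the two bond formations, secured because silyl migration does not occur in ether until HMPA is added. The unbranched primary iodide favours substitution over elimination, and the slight deficit of t-BuLi leaves no free alkyllithium to attack the benzylic OCH2 group or the iodide.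

Step 5
Reactants: 11 racemic 2-[4-(4-benzyloxy-3-methoxyphenyl)-2-(tert-butyldimethylsilyloxy)butyl]-2-undecyl-1,3-dithiane
Product: 12 racemic 4-(4-benzyloxy-3-methoxyphenyl)-1-(2-undecyl-1,3-dithian-2-yl)butan-2-ol
Conditions: Bu4NF, THF, rt
Reagents that add atoms: none
Why: Fluoride-mediated desilylation, driven by the strong Si–F bond, should free the C3 hydroxyl while no carbonyl group is yet present that the basic fluoride could enolise, and the dithiane and benzyl ether are inert.

Step 6
Reactants: 12 racemic 4-(4-benzyloxy-3-methoxyphenyl)-1-(2-undecyl-1,3-dithian-2-yl)butan-2-ol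
Product: 13 racemic 1-(4-benzyloxy-3-methoxyphenyl)-3-hydroxyhexadecan-5-one
Conditions: I2, NaHCO3, acetone/H2O, 0 °C
Reagents that add atoms: water, O
Why: Oxidative dithiane hydrolysis, in which iodine activates sulfur, the ring opens to a thionium ion that water captures, and collapse gives the C5 ketone; doing it while C3 is still an alcohol means no 1,3-diketone with an iodinatable C4 methylene meets iodine, and bicarbonate at 0 °C should be tolerated by the aldol.

Step 7
Reactants: 13 racemic 1-(4-benzyloxy-3-methoxyphenyl)-3-hydroxyhexadecan-5-one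
Product: 14 1-(4-benzyloxy-3-methoxyphenyl)hexadecane-3,5-dione
Conditions: DMP (1.2 equiv), pyridine, CH2Cl2, 0 °C to rt
Reagents that add atoms: none
Why: Dess–Martin oxidation by ligand exchange at iodine and loss of the carbinol hydrogen is an established way from β-hydroxy ketones to 1,3-diketones under nearly neutral conditions, the oxidant being kept to a slight excess to spare the C4 methylene; the C3 stereocentre disappears here.

Step 8
Reactants: 14 1-(4-benzyloxy-3-methoxyphenyl)hexadecane-3,5-dione
Product: 15 [12]-gingerdione, 1-(4-hydroxy-3-methoxyphenyl)hexadecane-3,5-dione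
Conditions: H2 (1 atm), 10% Pd/C, EtOAc, rt
Reagents that add atoms: none
Why: Catalytic hydrogenolysis of the benzyl aryl ether on palladium should free the phenol at room temperature, conditions under which the diketone and the arene are not reduced and which are applied only after all sulfur has left the molecule.

**Compound list**

1 | 4-benzyloxy-3-methoxybenzyl alcohol | COc1cc(CO)ccc1OCc1ccccc1 | starting material
2 | 4-benzyloxy-3-methoxybenzyl chloride | COc1cc(CCl)ccc1OCc1ccccc1 | intermediate
3 | allylmagnesium bromide | C=CC[Mg]Br | starting material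
4 | 4-(4-benzyloxy-3-methoxyphenyl)but-1-ene | C=CCCc1ccc(OCc2ccccc2)c(OC)c1 | intermediate
5 | racemic 2-[2-(4-benzyloxy-3-methoxyphenyl)ethyl]oxirane | COc1cc(CCC2CO2)ccc1OCc1ccccc1 | intermediate
6 | 2-(tert-butyldimethylsilyl)-1,3-dithiane | CC(C)(C)[Si](C)(C)C1SCCCS1 | starting material
7 | 1-iodoundecane | CCCCCCCCCCCI | starting material
8 | 2-lithio-2-(tert-butyldimethylsilyl)-1,3-dithiane | CC(C)(C)[Si](C)(C)C1([Li])SCCCS1 | intermediate
9 | racemic lithium 4-(4-benzyloxy-3-methoxyphenyl)-1-[2-(tert-butyldimethylsilyl)-1,3-dithian-2-yl]butan-2-olate | COc1cc(CCC(O[Li])CC2([Si](C)(C)C(C)(C)C)SCCCS2)ccc1OCc1ccccc1 | intermediate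
10 | racemic 2-lithio-2-[4-(4-benzyloxy-3-methoxyphenyl)-2-(tert-butyldimethylsilyloxy)butyl]-1,3-dithiane | COc1cc(CCC(CC2([Li])SCCCS2)O[Si](C)(C)C(C)(C)C)ccc1OCc1ccccc1 | intermediate
11 | racemic 2-[4-(4-benzyloxy-3-methoxyphenyl)-2-(tert-butyldimethylsilyloxy)butyl]-2-undecyl-1,3-dithiane | CCCCCCCCCCCC1(CC(CCc2ccc(OCc3ccccc3)c(OC)c2)O[Si](C)(C)C(C)(C)C)SCCCS1 | intermediate
12 | racemic 4-(4-benzyloxy-3-methoxyphenyl)-1-(2-undecyl-1,3-dithian-2-yl)butan-2-ol | CCCCCCCCCCCC1(CC(O)CCc2ccc(OCc3ccccc3)c(OC)c2)SCCCS1 | intermediate
13 | racemic 1-(4-benzyloxy-3-methoxyphenyl)-3-hydroxyhexadecan-5-one | CCCCCCCCCCCC(=O)CC(O)CCc1ccc(OCc2ccccc2)c(OC)c1 | intermediate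
14 | 1-(4-benzyloxy-3-methoxyphenyl)hexadecane-3,5-dione | CCCCCCCCCCCC(=O)CC(=O)CCc1ccc(OCc2ccccc2)c(OC)c1 | intermediate
15 | [12]-gingerdione, 1-(4-hydroxy-3-methoxyphenyl)hexadecane-3,5-dione | CCCCCCCCCCCC(=O)CC(=O)CCc1ccc(O)c(OC)c1 | target

**Step count**

Total steps: 8. Longest linear sequence: 8 steps (1 to 15); compounds 3, 6 and 7 are purchased.

**Steps most likely to fail**

Step 4. The relay may stall after the first bond: silyl migration can be incomplete, or the rearranged carbanion can be lost by proton transfer or by elimination of HI from the iodide. The fallback separates the two bond formations and sets out from epoxide 5. Dodecanal and propane-1,3-dithiol (BF3·OEt2, CH2Cl2) would give 2-undecyl-1,3-dithiane F1. n-BuLi (THF, −30 °C) would convert it into 2-lithio-2-undecyl-1,3-dithiane F2. Addition of 5 (THF/DMPU, −78 to 0 °C, Corey–Seebach opening at the CH2 carbon) would give lithium 4-(4-benzyloxy-3-methoxyphenyl)-1-(2-undecyl-1,3-dithian-2-yl)butan-2-olate F3. Quenching with water returns the route at alcohol 12, so step 5 is no longer needed.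

Step 6. Hydrolysis at the fully substituted dithiane carbon may be slow, and while it is pushed the β-hydroxy ketone may suffer retro-aldol cleavage or dehydration in the bicarbonate medium. The fallback keeps the C3 oxygen silylated during unmasking and sets out from 11. Alkylative hydrolysis (MeI, CaCO3, MeCN/H2O, 45 °C) would give racemic 1-(4-benzyloxy-3-methoxyphenyl)-3-(tert-butyldimethylsilyloxy)hexadecan-5-one F4. Acidic desilylation (HF·pyridine, THF, 0 °C to rt) would then give 13, where the route is rejoined; steps 5 and 6 are replaced.

Step 7. The product may be oxidised further at the doubly activated C4 methylene, or the aldol may dehydrate to an enone before it is oxidised. The fallback moves the oxidation ahead of the unmasking and sets out from 12. Parikh–Doering oxidation (SO3·pyridine, DMSO, iPr2NEt, CH2Cl2, 0 °C) would give 4-(4-benzyloxy-3-methoxyphenyl)-1-(2-undecyl-1,3-dithian-2-yl)butan-2-one F5, which has no 1,3-dicarbonyl methylene. Hydrolysis with the thiophilic divalent mercury salt Hg(ClO4)2 (CaCO3, THF/H2O, 0 °C), which carries no electrophilic halogen, would give 14, where the route is rejoined; steps 6 and 7 are replaced.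

**Further compounds**

F1 | step 4 | 2-undecyl-1,3-dithiane | CCCCCCCCCCCC1SCCCS1
F2 | step 4 | 2-lithio-2-undecyl-1,3-dithiane | CCCCCCCCCCCC1([Li])SCCCS1
F3 | step 4 | racemic lithium 4-(4-benzyloxy-3-methoxyphenyl)-1-(2-undecyl-1,3-dithian-2-yl)butan-2-olate | CCCCCCCCCCCC1(CC(O[Li])CCc2ccc(OCc3ccccc3)c(OC)c2)SCCCS1
F4 | step 6 | racemic 1-(4-benzyloxy-3-methoxyphenyl)-3-(tert-butyldimethylsilyloxy)hexadecan-5-one | CCCCCCCCCCCC(=O)CC(CCc1ccc(OCc2ccccc2)c(OC)c1)O[Si](C)(C)C(C)(C)C
F5 | step 7 | 4-(4-benzyloxy-3-methoxyphenyl)-1-(2-undecyl-1,3-dithian-2-yl)butan-2-one | CCCCCCCCCCCC1(CC(=O)CCc2ccc(OCc3ccccc3)c(OC)c2)SCCCS1
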